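## The problem

- The target is a eudesmane. Locants used throughout: ring A = C1–C5 and C10; ring B = C5–C10; C14 = methyl on C10; C15 = methyl on C4; C11(=C13)–C12 = acrylate on C7. The two six-membered rings share C5–C10, and a tetrasubstituted C4=C5 alkene is bonded directly to the quaternary C10.
- The four stereocentres (C3 S, C7 R, C8 R, C10 R) carry the C3 isobutyrate, the C7 acrylate, the C8 acetate and the C14 methyl all on the β-face.
- C10 is the only quaternary centre and the hardest to set. C7 can be made on an open chain with an auxiliary and is the natural control element for C10. C3 and C8 are carbinol centres that hydride can set late from the α-face, away from the axial C14 methyl.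
- The 8β-oxygen is axial on ring B and 1,3-syn to C14. A chain that already carries it cannot be trusted to steer ring closure to the right C10 epimer, and this decides the order in which C8 and C10 are made.
- Fragile features:
  - the 2-substituted acrylate (does not survive hydrogenation, bulky hydride or amide base);
  - the cis 8β-hydroxy/C12-ester pair (closes to the γ-lactone whenever O8 is a free alkoxide);
  - the acid-ionisable allylic C3 ester;
  - the need to tell O3 from O8 for two different acyl groups.
- The enabling feature: C4=C5, flanked by the future carbinol C3 and by quaternary C10, is the alkyne-derived bond of a cyclohexa-1,4-diene (C1=C2, C4=C5). A diene C10=C1–C2=C3 and an alkyne C4≡C5, joined by the tether C6–C9, give rings A and B in one cycloaddition; C10 cannot aromatise and C3 emerges as the only doubly allylic methylene.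

## Retrosynthesis

**Ester pattern (28 ⇐ 27 ⇐ 26 ⇐ 25).** The C8–O acetyl bond is cut last and the C3–O isobutyryl bond before it. Putting the isobutyrate on while O8 is still silylated (25 → 26) differentiates the two oxygens without any selectivity problem. The acetate must be last because its precursor 27 is the lactonisation-prone cis hydroxy ester. The forward steps need only a non-basic desilylation and two routine acylations.

**Acrylate (25 ⇐ 23 ⇐ 21).** C11=C13 is cut back to a CH2CO2Me arm (Mannich reaction, then elimination). The alternative of carrying the acrylate from an earlier stage fails, because it would have to survive the C1=C2 hydrogenation and the bulky-hydride reduction at C8. The arm in 21 is an ordinary ester and the only enolisable carbonyl there. The forward step must tolerate a free 3-OH (handled as its alkoxide).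

**Carbinols C3 and C8 (21 ⇐ 20 ⇐ 18).** Both C–H bonds are cut to carbonyls. Ring B of enedione 18 is a chair with C14 axial. A bulky hydride must therefore enter C8 equatorially and give the axial 8β-alkoxide; this is silylated at once to 20. A small hydride with CeCl3 then adds axially to C3 to give the 3β-alcohol 21. Reaching C8 through a ketone also frees the ring-forming step from having to carry an 8β-oxygen.

**Oxidation level of ring A (18 ⇐ 17 ⇐ 16 ⇐ 15).** C1–C2 is dehydrogenated and the C3 and C8 carbonyls are taken back to a CH2 and a carbinol. Going forward: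
- one hexavalent-chromium oxidation of 16 makes both carbonyls (C3 is the only doubly allylic position);
- RhCl(PPh3)3 then removes only the disubstituted alkene;
- 16 comes from 15 by desilylation.

Hydrogenating first and oxidising afterwards would lose the regiocontrol between C3 and C6.

**Key disconnection (15 ⇐ 14).** C3–C4 and C5–C10 are cut, opening both rings to the acyclic dienyne 14.
- Against a ring-B Diels–Alder (C5–C6/C9–C10) or a C7–C8 closure, this cut delivers the C4=C5 alkene, the quaternary C10 and the correct carbon oxidation pattern in one step from a chain with two stereocentres.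
- The C8 configuration in the chain is chosen as S (8α after closure), not the 8β of the target. With 8α, the chair leading to the 10β-methyl product has the C7 arm and the C8 silyloxy group both equatorial, and the competing chair has both axial with the oxygen syn to C14.
- An 8β-oxygen would instead sit axial and syn to C14 in the desired chair. The competing chair would cost only an axial CH2CO2Me next to the sp-hybridised C5, so the bias would be weak and probably mismatched.
- The forward reaction must reach an s-cis diene despite the (Z)-methyl; zerovalent nickel is used to do this near room temperature.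

**Diene and C8 (14 ⇐ 13 ⇐ 12 ⇐ 9 + 11; 11 ⇐ 10).** C2=C3 is cut (Wittig), then C8–C9 (vinylogous Mukaiyama aldol of aldehyde 9 with the silyl dienol ether 11 of 3-methylbut-2-enal). The aldol gives the (E)-trisubstituted C10=C1 alkene directly, with the tether trans to C2. The two CH2 groups on C7 of 9 are similar in size, so a chiral boron Lewis acid must choose the aldehyde face.

**C7 (9 ⇐ 8 ⇐ 7 ⇐ 4 + 5; 4 ⇐ 1 + 2).** The C7–C11 bond is cut by an Evans alkylation of the hex-4-ynoyl imide 4 with methyl bromoacetate 5. The imide is then taken to aldehyde 9 through thioester 8, so that the methyl ester is never exposed to hydride. All starting materials (1, 2, 5, 10) are commercial.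

## Roads not taken

**Alternative 1: chromium allylation closing ring B.**
- Cut and key step: C7–C8. An aldehyde–allylic bromide A2 (ring A complete, C9 aldehyde arm on C10, (Z)-2-(bromomethyl)enoate arm on C5) is treated with CrCl2 (divalent chromium). The allylchromium adds through C7 to the C8 aldehyde, closes ring B, sets C7 and C8 and unveils the C11=C13 methylene. The product A1 is one acetylation from the target and is the same compound as 27.
- Merits: the acrylate is born last and never meets hydrogen, hydride or amide base; no α-methylenation and no protecting group on O8 are needed.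
- Weak points:
  - all the difficulty of ring A (tetrasubstituted alkene, quaternary C10, C3 carbinol) is moved into A2 and not solved by the key step;
  - the two new centres must be set relative to a remote C10, and the required 8β-alkoxide is axial and syn to C14 in the cyclic transition state;
  - a cis chromium alkoxide next to the ester is set up to close to the α-methylene lactone, from which the open hydroxy ester is hard to recover.
- Comparison: in endgame economy this road is better. The chosen plan offers in return an auxiliary-set C7, a C10 set under a diequatorial tether, a C8 set by a predictable hindered-hydride reduction, and an O8 that is silylated from the moment it is formed.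

**Alternative 2: quinone Diels–Alder for ring B.**
- Cut and key step: C5–C6 and C9–C10. 2-Methoxy-5-methyl-1,4-benzoquinone A4 and 2-silyloxybutadiene A5 combine under TiCl2(BINOLate) (tetravalent titanium) to give the cis-fused adduct A3, with the angular methyl in place.
- Merits: a catalytic asymmetric step makes the quaternary centre from very cheap materials, and the C8 oxygen arrives as a silyl enol ether. The opening is shorter and more scalable than the eight steps needed here to reach 14.
- Weak points:
  - A3 is misfunctionalised: the C1 carbonyl must be deleted, C4 must gain a methyl and become an alkene carbon, C5 must lose its hydrogen, and C3 must change from enol ether to carbinol;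
  - the acetic ester arm must be introduced at C7 regioselectively (against C9) and stereoselectively;
  - regiochemistry and enantioselectivity for this particular 2,5-disubstituted quinone are not assured.
- Comparison: the opening is better, but the corrective redox and C–C steps outweigh it. The chosen plan's cycloadduct 15 already has the right carbon skeleton and the right unsaturation.

**Alternative 3: tandem dienyne metathesis.**
- Cut and key step: C5=C6 and C3=C4. The acyclic dienyne A7 with second-generation Grubbs catalyst, RuCl2(H2IMes)(PCy3)(=CHPh), closes ring B onto the propynyl alkyne and then ring A onto the prenyl-type alkene with loss of isobutene, giving the 3,5-diene A6.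
- Merits: this relay is a more reliable ring-forming reaction than a nickel cycloaddition of a (Z)-methyl diene, is catalytic, and tolerates the ester and silyl ether.
- Weak points:
  - it creates no stereocentre, so the quaternary C10 with its alkynyl, methyl and two chain substituents must be made enantioselectively on an open chain;
  - the heteroannular 3,5-diene must then be converted regio- and stereoselectively into the 3β-oxy-4-ene, which has no clean solution.
- Comparison: the ring closure itself is better here. The chosen plan sets C10 in the ring-forming event and delivers C3 as a doubly allylic CH2 ready for oxidation.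

Key step: step 9

Assumption: the B-phenyl oxazaborolidinone from N-tosyl-D-tryptophan is taken to direct the dienolate to the Si face of aldehyde 9; if the sense is the opposite, the L-tryptophan-derived reagent is used and nothing else changes.

Step 1
Reactants: 1 hex-4-ynoic acid; 2 (4S)-4-benzyl-1,3-oxazolidin-2-one
Product: 4 (4S)-4-benzyl-3-(hex-4-ynoyl)-1,3-oxazolidin-2-one, via hex-4-ynoic pivalic anhydride 3 (not isolated)
Conditions: PivCl, Et3N, THF, −20 °C; then 2, LiCl, rt
Reagents that add atoms: pivaloyl chloride, CC(C)(C)C(Cl)=O (its acyl group is present only in 3)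
Why: N-acylation of the oxazolidinone through the mixed anhydride with LiCl/Et3N activation; the auxiliary attacks the unhindered hex-4-ynoyl carbonyl of 3 and the alkyne is a spectator.

Step 2
Reactants: 4; 5 methyl bromoacetate
Product: 7 methyl (3R)-3-{[(4S)-4-benzyl-2-oxo-1,3-oxazolidin-3-yl]carbonyl}hept-5-ynoate, via sodium enolate 6 (not isolated)
Conditions: NaN(SiMe3)2, THF, −78 °C; then 5, −78 → −40 °C
Reagents that add atoms: sodium bis(trimethylsilyl)amide, C[Si](C)(C)[N-][Si](C)(C)C.[Na+] (sodium of 6 only)
Why: Evans asymmetric alkylation; the chelated (Z)-enolate 6 is attacked by the bromoacetate on the face opposite the benzyl group, which sets C7 (R), the same sense as the known allylation of the propionyl imide of this auxiliary.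

Step 3
Reactants: 7
Product: 8 methyl (3R)-3-[(ethylsulfanyl)carbonyl]hept-5-ynoate
Conditions: EtSH, n-BuLi, THF, 0 °C
Reagents that add atoms: ethanethiol, CCS
Why: Thiolate transacylation of the imide at its exocyclic carbonyl, the most electrophilic acyl group present; the auxiliary is released for recovery and C7 is not enolised at 0 °C.

Step 4
Reactants: 8
Product: 9 methyl (3R)-3-formylhept-5-ynoate
Conditions: Et3SiH, 10% Pd/C, acetone, rt
Reagents that add atoms: none
Why: Fukuyama reduction (palladium insertion into C–S, hydride transfer from silane, reductive elimination) gives the aldehyde without hydride reagents, so the methyl ester is untouched and C7 is not epimerised.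

Step 5
Reactants: 10 3-methylbut-2-enal
Product: 11 tert-butyl(dimethyl){[(1E)-3-methylbuta-1,3-dien-1-yl]oxy}silane
Conditions: TBSOTf, Et3N, Et2O, 0 °C → rt
Reagents that add atoms: tert-butyldimethylsilyl trifluoromethanesulfonate, CC(C)(C)[Si](C)(C)OS(=O)(=O)C(F)(F)F
Why: Soft enolisation by γ-deprotonation and O-silylation of the enal gives the (E)-silyl dienol ether, the vinylogous nucleophile for step 6.

Step 6
Reactants: 9; 11
Product: 12 methyl (3R,4S,6E)-3-(but-2-yn-1-yl)-4-hydroxy-6-methyl-8-oxooct-6-enoate
Conditions: B-phenyl oxazaborolidinone of N-tosyl-D-tryptophan, i-PrOH, EtCN, −78 °C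
Reagents that add atoms: none
Why: Asymmetric vinylogous Mukaiyama aldol; the dienol ether attacks the boron-bound aldehyde through its terminal CH2 (C9) and regenerates the (E)-enal, with i-PrOH taking up the silyl group. The aldehyde has little intrinsic facial bias because the two CH2 groups on C7 are alike, so the chiral Lewis acid sets C8 (S).

Step 7
Reactants: 12
Product: 13 methyl (3R,4S,6E)-3-(but-2-yn-1-yl)-6-methyl-8-oxo-4-[(triethylsilyl)oxy]oct-6-enoate
Conditions: TESOTf, 2,6-lutidine, CH2Cl2, −78 °C
Reagents that add atoms: triethylsilyl trifluoromethanesulfonate, CC[Si](CC)(CC)OS(=O)(=O)C(F)(F)F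
Why: Silylation of the secondary alcohol with silyl triflate and hindered base, done at once so that the γ-hydroxy ester cannot lactonise; the enal tolerates these conditions.

Step 8
Reactants: 13
Product: 14 methyl (3R,4S,6E)-3-(but-2-yn-1-yl)-6-methyl-4-[(triethylsilyl)oxy]nona-6,8-dienoate
Conditions: Ph3PCH3Br, KOt-Bu, THF, 0 °C
Reagents that add atoms: methyltriphenylphosphonium bromide, C[P+](c1ccccc1)(c1ccccc1)c1ccccc1.[Br-]
Why: Wittig methylenation of the enal gives the terminal diene; the non-stabilised ylide reacts with the aldehyde far faster than with the ester and does not touch the C10=C1 geometry.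

Step 9
Reactants: 14
Product: 15 methyl 2-[(2R,3S,4aS)-4a,8-dimethyl-3-[(triethylsilyl)oxy]-1,2,3,4,4a,7-hexahydronaphthalen-2-yl]acetate (8α-silyloxy eudesma-1,4-diene with the C7 acetic ester arm)
Conditions: Ni(cod)2 (10 mol %), tris(2-biphenylyl) phosphite (30 mol %), THF, high dilution, 25 → 55 °C
Reagents that add atoms: none
Why: Zerovalent nickel with a bulky triaryl phosphite binds the alkyne and the s-cis diene; oxidative cyclisation forms C5–C10 and gives an allyl/vinyl nickelacycle, and reductive elimination forms C3–C4 and releases the cyclohexa-1,4-diene. The closest known reaction type is the nickel-catalysed intramolecular [4+2] cycloaddition of unactivated dienynes to bicyclic cyclohexa-1,4-dienes, including substrates substituted at the tethered diene terminus that give angular quaternary carbons. Ring B closes by the C5–C10 bond through the four-carbon tether C6–C9, exo to both π-systems, in a chair-like array; ring A closes as the six-membered cycloadduct when C3–C4 forms. C10 is the only new stereocentre and is controlled by C7 and C8 together: in the chair leading to the 10β-methyl product the ester arm and the silyloxy group are both equatorial, whereas the other chair has both axial and puts the silyloxy group 1,3-syn to the C10 methyl. The step needs diastereofacial selectivity at C10 (secured by the 7,8-trans tether), the (E)-geometry at C10=C1 that puts the tether outside and the methyl inside (secured in step 6), and intramolecular coupling in preference to alkyne or diene oligomerisation (secured by dilution and mild temperature, which also avoids thermal 1,5-hydrogen shifts of the (Z)-methyl diene). The alkyne carbons become C4=C5 directly, C10 cannot aromatise, and the ester and silyl ether are spectators.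

Step 10
Reactants: 15
Product: 16 methyl 2-[(2R,3S,4aS)-3-hydroxy-4a,8-dimethyl-1,2,3,4,4a,7-hexahydronaphthalen-2-yl]acetate
Conditions: HF·pyridine, pyridine, THF, 0 °C
Reagents that add atoms: none
Why: Buffered fluoride cleavage of the equatorial triethylsilyl ether; no alkoxide is formed, so the trans γ-hydroxy ester is not driven to a lactone.

Step 11
Reactants: 16
Product: 17 methyl 2-[(2R,4aS)-4a,8-dimethyl-3,7-dioxo-1,2,3,4,4a,7-hexahydronaphthalen-2-yl]acetate
Conditions: CrO3, 3,5-dimethylpyrazole, CH2Cl2, −20 °C
Reagents that add atoms: chromium trioxide, O=[Cr](=O)=O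
Why: The hexavalent chromium–pyrazole complex oxidises the secondary alcohol to the C8 ketone and the doubly allylic C3 methylene to the cross-conjugated dienone (allylic oxidation) in one operation. C3 is the only doubly allylic CH2 and C10 bears no hydrogen, so neither a regioisomer nor aromatisation is open.

Step 12
Reactants: 17
Product: 18 methyl 2-[(2R,4aR)-4a,8-dimethyl-3,7-dioxo-1,2,3,4,4a,5,6,7-octahydronaphthalen-2-yl]acetate
Conditions: H2 (1 atm), RhCl(PPh3)3 (10 mol %), benzene, rt
Reagents that add atoms: none
Why: Homogeneous hydrogenation with the monovalent rhodium complex reduces the disubstituted C1=C2 bond of the cross-conjugated dienone and leaves the tetrasubstituted C4=C5 bond and both carbonyls, as in the 1,2-reduction of 4-methyl-1,4-dien-3-ones of the santonin type.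

Step 13
Reactants: 18
Product: 20 methyl 2-[(2R,3R,4aR)-4a,8-dimethyl-7-oxo-3-[(triethylsilyl)oxy]-1,2,3,4,4a,5,6,7-octahydronaphthalen-2-yl]acetate, via lithium 8β-alkoxide 19 (not isolated)
Conditions: LiBH(s-Bu)3 (1.05 equiv), THF, −78 °C; then TESOTf, −78 → −40 °C
Reagents that add atoms: lithium tri-sec-butylborohydride, [Li+].CCC(C)[BH-](C(C)CC)C(C)CC (lithium of 19 only); triethylsilyl trifluoromethanesulfonate, CC[Si](CC)(CC)OS(=O)(=O)C(F)(F)F
Why: The bulky hydride attacks the saturated C8 ketone equatorially because the axial β-face is blocked by the 1,3-related axial C14 methyl, giving the axial 8β-alkoxide 19 (C8 R, cis to the C7 arm). The hindered, β,β-disubstituted enone reacts more slowly, and in situ silylation at low temperature traps the alkoxide before it can attack the neighbouring ester.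

Step 14
Reactants: 20
Product: 21 methyl 2-[(2R,3R,4aR,7S)-7-hydroxy-4a,8-dimethyl-3-[(triethylsilyl)oxy]-1,2,3,4,4a,5,6,7-octahydronaphthalen-2-yl]acetate
Conditions: NaBH4, CeCl3·7H2O, MeOH, −20 °C
Reagents that add atoms: none
Why: Luche 1,2-reduction; hydride adds axially to the cerium-activated enone from the α-face, anti to the C14 methyl, giving the pseudo-equatorial 3β-alcohol (C3 S), while the ester and silyl ether are inert.

Step 15
Reactants: 21
Product: 23 methyl 3-(dimethylamino)-2-[(2R,3R,4aR,7S)-7-hydroxy-4a,8-dimethyl-3-[(triethylsilyl)oxy]-1,2,3,4,4a,5,6,7-octahydronaphthalen-2-yl]propanoate (both C11 epimers), via dilithium alkoxide–enolate 22 (not isolated)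
Conditions: LiN(i-Pr)2 (2.3 equiv), THF, −78 °C; then CH2=NMe2+ I−, −78 → 0 °C; aq. NH4Cl
Reagents that add atoms: lithium diisopropylamide, CC(C)[N-]C(C)C.[Li+] (lithium of 22 only); N,N-dimethylmethyleneiminium iodide, C=[N+](C)C.[I-]
Why: Mannich reaction of the ester enolate with Eschenmoser's salt; the first equivalent of base makes the C3 alkoxide, the second the only available enolate (C11), which is aminomethylated. There is no β-leaving group, any O-aminomethyl ether at O3 hydrolyses on work-up, and the new C11 centre is removed in step 16.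

Step 16
Reactants: 23
Product: 25 methyl 2-[(2R,3R,4aR,7S)-7-hydroxy-4a,8-dimethyl-3-[(triethylsilyl)oxy]-1,2,3,4,4a,5,6,7-octahydronaphthalen-2-yl]prop-2-enoate, via trimethylammonium iodide 24 (not isolated)
Conditions: MeI, MeOH, rt; evaporate; DBU, CH2Cl2, rt
Reagents that add atoms: iodomethane, CI (its methyl group and iodide are present only in 24)
Why: N-Quaternisation followed by base-induced β-elimination of trimethylamine, the classical α-methylenation sequence, unveils the C11=C13 acrylate under conditions that leave the free 3-OH and the silyl ether alone.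

Step 17
Reactants: 25
Product: 26 methyl 2-[(2R,3R,4aR,7S)-4a,8-dimethyl-7-[(2-methylpropanoyl)oxy]-3-[(triethylsilyl)oxy]-1,2,3,4,4a,5,6,7-octahydronaphthalen-2-yl]prop-2-enoate
Conditions: i-PrCOCl, pyridine, DMAP (cat.), CH2Cl2, 0 °C → rt
Reagents that add atoms: 2-methylpropanoyl chloride, CC(C)C(Cl)=O
Why: DMAP-catalysed acylation of the unhindered allylic 3β-alcohol; O8 is still silylated, which is what distinguishes the two ester positions.

Step 18
Reactants: 26
Product: 27 methyl 2-[(2R,3R,4aR,7S)-3-hydroxy-4a,8-dimethyl-7-[(2-methylpropanoyl)oxy]-1,2,3,4,4a,5,6,7-octahydronaphthalen-2-yl]prop-2-enoate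
Conditions: HF·pyridine, pyridine, THF, 0 °C → rt
Reagents that add atoms: none
Why: Buffered fluoride desilylation generates the 8β-alcohol without an alkoxide, so neither lactonisation onto the acrylate ester nor ionisation of the allylic isobutyrate is promoted.

Step 19
Reactants: 27
Product: 28 methyl 2-[(2R,3R,4aR,7S)-3-(acetyloxy)-4a,8-dimethyl-7-[(2-methylpropanoyl)oxy]-1,2,3,4,4a,5,6,7-octahydronaphthalen-2-yl]prop-2-enoate (CNP0127901.1)
Conditions: Ac2O, Et3N, DMAP, CH2Cl2, 0 °C → rt
Reagents that add atoms: acetic anhydride, CC(=O)OC(C)=O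
Why: DMAP-catalysed acetylation of the hindered axial 8β-alcohol completes the target; carried out directly on crude 27 to outrun lactonisation.

## Compound list

1 | hex-4-ynoic acid | CC#CCCC(=O)O | starting material
2 | (4S)-4-benzyl-1,3-oxazolidin-2-one | O=C1N[C@@H](Cc2ccccc2)CO1 | starting material
3 | hex-4-ynoic 2,2-dimethylpropanoic (pivalic) anhydride | CC#CCCC(=O)OC(=O)C(C)(C)C | intermediate (not isolated)
4 | (4S)-4-benzyl-3-(hex-4-ynoyl)-1,3-oxazolidin-2-one | CC#CCCC(=O)N1[C@@H](Cc2ccccc2)COC1=O | intermediate
5 | methyl bromoacetate | COC(=O)CBr | starting material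
6 | sodium (Z)-enolate of 4 | CC#CC/C=C(\[O-])N1[C@@H](Cc2ccccc2)COC1=O.[Na+] | intermediate (not isolated)
7 | methyl (3R)-3-{[(4S)-4-benzyl-2-oxo-1,3-oxazolidin-3-yl]carbonyl}hept-5-ynoate | CC#CC[C@H](CC(=O)OC)C(=O)N1[C@@H](Cc2ccccc2)COC1=O | intermediate
8 | methyl (3R)-3-[(ethylsulfanyl)carbonyl]hept-5-ynoate | CC#CC[C@H](CC(=O)OC)C(=O)SCC | intermediate
9 | methyl (3R)-3-formylhept-5-ynoate | CC#CC[C@H](CC(=O)OC)C=O | intermediate
10 | 3-methylbut-2-enal | CC(C)=CC=O | starting material
11 | tert-butyl(dimethyl){[(1E)-3-methylbuta-1,3-dien-1-yl]oxy}silane | CC(=C)/C=C/O[Si](C)(C)C(C)(C)C | intermediate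
12 | methyl (3R,4S,6E)-3-(but-2-yn-1-yl)-4-hydroxy-6-methyl-8-oxooct-6-enoate | CC#CC[C@H](CC(=O)OC)[C@@H](O)C/C(C)=C/C=O | intermediate
13 | methyl (3R,4S,6E)-3-(but-2-yn-1-yl)-6-methyl-8-oxo-4-[(triethylsilyl)oxy]oct-6-enoate | CC#CC[C@H](CC(=O)OC)[C@@H](O[Si](CC)(CC)CC)C/C(C)=C/C=O | intermediate
14 | methyl (3R,4S,6E)-3-(but-2-yn-1-yl)-6-methyl-4-[(triethylsilyl)oxy]nona-6,8-dienoate | CC#CC[C@H](CC(=O)OC)[C@@H](O[Si](CC)(CC)CC)C/C(C)=C/C=C | intermediate
15 | methyl 2-[(2R,3S,4aS)-4a,8-dimethyl-3-[(triethylsilyl)oxy]-1,2,3,4,4a,7-hexahydronaphthalen-2-yl]acetate | COC(=O)C[C@H]1CC2=C(C)CC=C[C@]2(C)C[C@@H]1O[Si](CC)(CC)CC | intermediate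
16 | methyl 2-[(2R,3S,4aS)-3-hydroxy-4a,8-dimethyl-1,2,3,4,4a,7-hexahydronaphthalen-2-yl]acetate | COC(=O)C[C@H]1CC2=C(C)CC=C[C@]2(C)C[C@@H]1O | intermediate
17 | methyl 2-[(2R,4aS)-4a,8-dimethyl-3,7-dioxo-1,2,3,4,4a,7-hexahydronaphthalen-2-yl]acetate | COC(=O)C[C@H]1CC2=C(C)C(=O)C=C[C@]2(C)CC1=O | intermediate
18 | methyl 2-[(2R,4aR)-4a,8-dimethyl-3,7-dioxo-1,2,3,4,4a,5,6,7-octahydronaphthalen-2-yl]acetate | COC(=O)C[C@H]1CC2=C(C)C(=O)CC[C@]2(C)CC1=O | intermediate
19 | lithium (2R,3R,4aR)-3-(2-methoxy-2-oxoethyl)-4a,8-dimethyl-7-oxo-1,2,3,4,4a,5,6,7-octahydronaphthalen-2-olate (8β-alkoxide) | COC(=O)C[C@H]1CC2=C(C)C(=O)CC[C@]2(C)C[C@H]1[O-].[Li+] | intermediate (not isolated)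
20 | methyl 2-[(2R,3R,4aR)-4a,8-dimethyl-7-oxo-3-[(triethylsilyl)oxy]-1,2,3,4,4a,5,6,7-octahydronaphthalen-2-yl]acetate | COC(=O)C[C@H]1CC2=C(C)C(=O)CC[C@]2(C)C[C@H]1O[Si](CC)(CC)CC | intermediate
21 | methyl 2-[(2R,3R,4aR,7S)-7-hydroxy-4a,8-dimethyl-3-[(triethylsilyl)oxy]-1,2,3,4,4a,5,6,7-octahydronaphthalen-2-yl]acetate | COC(=O)C[C@H]1CC2=C(C)[C@@H](O)CC[C@]2(C)C[C@H]1O[Si](CC)(CC)CC | intermediate
22 | dilithium C3-alkoxide/ester enolate of 21 | COC([O-])=C[C@H]1CC2=C(C)[C@@H]([O-])CC[C@]2(C)C[C@H]1O[Si](CC)(CC)CC.[Li+].[Li+] | intermediate (not isolated)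
23 | methyl 3-(dimethylamino)-2-[(2R,3R,4aR,7S)-7-hydroxy-4a,8-dimethyl-3-[(triethylsilyl)oxy]-1,2,3,4,4a,5,6,7-octahydronaphthalen-2-yl]propanoate (both C11 epimers) | CN(C)CC(C(=O)OC)[C@H]1CC2=C(C)[C@@H](O)CC[C@]2(C)C[C@H]1O[Si](CC)(CC)CC | intermediate
24 | N,N,N-trimethylammonium iodide of 23 | C[N+](C)(C)CC(C(=O)OC)[C@H]1CC2=C(C)[C@@H](O)CC[C@]2(C)C[C@H]1O[Si](CC)(CC)CC.[I-] | intermediate (not isolated)
25 | methyl 2-[(2R,3R,4aR,7S)-7-hydroxy-4a,8-dimethyl-3-[(triethylsilyl)oxy]-1,2,3,4,4a,5,6,7-octahydronaphthalen-2-yl]prop-2-enoate | C=C(C(=O)OC)[C@H]1CC2=C(C)[C@@H](O)CC[C@]2(C)C[C@H]1O[Si](CC)(CC)CC | intermediate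
26 | methyl 2-[(2R,3R,4aR,7S)-4a,8-dimethyl-7-[(2-methylpropanoyl)oxy]-3-[(triethylsilyl)oxy]-1,2,3,4,4a,5,6,7-octahydronaphthalen-2-yl]prop-2-enoate | C=C(C(=O)OC)[C@H]1CC2=C(C)[C@@H](OC(=O)C(C)C)CC[C@]2(C)C[C@H]1O[Si](CC)(CC)CC | intermediate
27 | methyl 2-[(2R,3R,4aR,7S)-3-hydroxy-4a,8-dimethyl-7-[(2-methylpropanoyl)oxy]-1,2,3,4,4a,5,6,7-octahydronaphthalen-2-yl]prop-2-enoate | C=C(C(=O)OC)[C@H]1CC2=C(C)[C@@H](OC(=O)C(C)C)CC[C@]2(C)C[C@H]1O | intermediate
28 | methyl 2-[(2R,3R,4aR,7S)-3-(acetyloxy)-4a,8-dimethyl-7-[(2-methylpropanoyl)oxy]-1,2,3,4,4a,5,6,7-octahydronaphthalen-2-yl]prop-2-enoate | C=C(C(=O)OC)[C@H]1CC2=C(C)[C@@H](OC(=O)C(C)C)CC[C@]2(C)C[C@H]1OC(C)=O | target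

## Step count and least certain steps

Total: 19 steps. Longest linear sequence: 18 steps (steps 1–4 and 6–19, from hex-4-ynoic acid); step 5 is a one-step side branch.

**Step 9 (key step).** The most likely failure is slow oxidative cyclisation: the (Z)-methyl on C10 strains the s-cis diene, so alkyne or diene oligomerisation can overtake the intramolecular coupling, and some material may leak through the diaxial chair. The fallback makes the tether cyclic, which removes rotors and makes the diaxial chair impossible.
- 14 is desilylated with HF·pyridine to methyl (3R,4S,6E)-3-(but-2-yn-1-yl)-4-hydroxy-6-methylnona-6,8-dienoate F1.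
- Acid catalysis (TsOH, CH2Cl2) lactonises it to (4R,5S)-4-(but-2-yn-1-yl)-5-[(2E)-2-methylpenta-2,4-dien-1-yl]oxolan-2-one F2.
- Cycloaddition of F2 under the same nickel catalysis should give the trans-fused lactone (3aR,8aS,9aS)-5,8a-dimethyl-3a,4,6,8a,9,9a-hexahydronaphtho[2,3-b]furan-2(3H)-one F3.
- LiOH opens F3 to 2-[(2R,3S,4aS)-3-hydroxy-4a,8-dimethyl-1,2,3,4,4a,7-hexahydronaphthalen-2-yl]acetic acid F4, and methylation of its carboxylate (MeI, K2CO3, DMF) returns to the route at 16.

**Step 6.** Double stereodifferentiation may be poor, because aldehyde 9 offers almost no intrinsic bias and an α-branched aliphatic aldehyde is a demanding partner for a catalytic vinylogous aldol; epimerisation of 9 at C7 is a second hazard. The fallback builds the diene by stoichiometric reagent control and carbometalation.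
- 9 is treated with B-allenyl-diisopinocampheylborane (the antipode giving the 8S alcohol) to give methyl (3R)-3-[(1S)-1-hydroxybut-3-yn-1-yl]hept-5-ynoate F5.
- Silylation (TESOTf, 2,6-lutidine) gives methyl (3R)-3-{(1S)-1-[(triethylsilyl)oxy]but-3-yn-1-yl}hept-5-ynoate F6.
- Zirconium-catalysed methylalumination of the terminal alkyne (AlMe3, cat. Cp2ZrCl2), then coupling of the alkenylalane with vinyl bromide (cat. Pd(PPh3)4, zerovalent palladium, ZnCl2) returns to the route at 14. The syn addition of methyl and aluminium gives the required (E)-diene.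

**Step 13.** Chemoselectivity may be incomplete: the bulky hydride may also reduce the C3 enone, or the 8β-alkoxide may lactonise before it is silylated. The fallback sets C8 before the C3 carbonyl exists.
- 16 is oxidised with Dess–Martin periodinane to methyl 2-[(2R,4aS)-4a,8-dimethyl-3-oxo-1,2,3,4,4a,7-hexahydronaphthalen-2-yl]acetate F7.
- LiBH(s-Bu)3 then TESOTf gives methyl 2-[(2R,3R,4aS)-4a,8-dimethyl-3-[(triethylsilyl)oxy]-1,2,3,4,4a,7-hexahydronaphthalen-2-yl]acetate F8.
- CrO3–3,5-dimethylpyrazole gives methyl 2-[(2R,3R,4aS)-4a,8-dimethyl-7-oxo-3-[(triethylsilyl)oxy]-1,2,3,4,4a,7-hexahydronaphthalen-2-yl]acetate F9.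
- Hydrogenation with RhCl(PPh3)3 returns to the route at 20.

**Step 4.** The palladium hydride may hydrosilylate or partly reduce the internal alkyne. The fallback avoids palladium: the imide 7 is cleaved reductively with NaBH4 in THF/H2O to methyl (3R)-3-(hydroxymethyl)hept-5-ynoate F10, which is oxidised without delay (Dess–Martin periodinane) to return at 9. The speed is needed because F10 can itself lactonise.

**Step 18.** The freed 8β-hydroxyl may lactonise onto the cis acrylate ester, or the allylic isobutyrate may ionise on long exposure to acidic fluoride. The fallback never frees the alcohol: 26 is treated with Ac2O and catalytic Cu(OTf)2, which exchanges the silyl ether directly for the acetate and arrives at 28. This fallback makes no new compound (entry F0).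

## Further compounds

F1 | step 9 | methyl (3R,4S,6E)-3-(but-2-yn-1-yl)-4-hydroxy-6-methylnona-6,8-dienoate | CC#CC[C@H](CC(=O)OC)[C@@H](O)C/C(C)=C/C=C
F2 | step 9 | (4R,5S)-4-(but-2-yn-1-yl)-5-[(2E)-2-methylpenta-2,4-dien-1-yl]oxolan-2-one | CC#CC[C@@H]1CC(=O)O[C@H]1C/C(C)=C/C=C
F3 | step 9 | (3aR,8aS,9aS)-5,8a-dimethyl-3a,4,6,8a,9,9a-hexahydronaphtho[2,3-b]furan-2(3H)-one | O=C1C[C@H]2CC3=C(C)CC=C[C@]3(C)C[C@@H]2O1
F4 | step 9 | 2-[(2R,3S,4aS)-3-hydroxy-4a,8-dimethyl-1,2,3,4,4a,7-hexahydronaphthalen-2-yl]acetic acid | O=C(O)C[C@H]1CC2=C(C)CC=C[C@]2(C)C[C@@H]1O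
F5 | step 6 | methyl (3R)-3-[(1S)-1-hydroxybut-3-yn-1-yl]hept-5-ynoate | CC#CC[C@H](CC(=O)OC)[C@@H](O)CC#C
F6 | step 6 | methyl (3R)-3-{(1S)-1-[(triethylsilyl)oxy]but-3-yn-1-yl}hept-5-ynoate | CC#CC[C@H](CC(=O)OC)[C@@H](O[Si](CC)(CC)CC)CC#C
F7 | step 13 | methyl 2-[(2R,4aS)-4a,8-dimethyl-3-oxo-1,2,3,4,4a,7-hexahydronaphthalen-2-yl]acetate | COC(=O)C[C@H]1CC2=C(C)CC=C[C@]2(C)CC1=O
F8 | step 13 | methyl 2-[(2R,3R,4aS)-4a,8-dimethyl-3-[(triethylsilyl)oxy]-1,2,3,4,4a,7-hexahydronaphthalen-2-yl]acetate | COC(=O)C[C@H]1CC2=C(C)CC=C[C@]2(C)C[C@H]1O[Si](CC)(CC)CC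
F9 | step 13 | methyl 2-[(2R,3R,4aS)-4a,8-dimethyl-7-oxo-3-[(triethylsilyl)oxy]-1,2,3,4,4a,7-hexahydronaphthalen-2-yl]acetate | COC(=O)C[C@H]1CC2=C(C)C(=O)C=C[C@]2(C)C[C@H]1O[Si](CC)(CC)CC
F10 | step 4 | methyl (3R)-3-(hydroxymethyl)hept-5-ynoate | CC#CC[C@H](CC(=O)OC)CO
F0 | step 18 | none | none
A1 | alternative 1 | methyl 2-[(2R,3R,4aR,7S)-3-hydroxy-4a,8-dimethyl-7-[(2-methylpropanoyl)oxy]-1,2,3,4,4a,5,6,7-octahydronaphthalen-2-yl]prop-2-enoate (8-O-deacetyl target) | C=C(C(=O)OC)[C@H]1CC2=C(C)[C@@H](OC(=O)C(C)C)CC[C@]2(C)C[C@H]1O
A2 | alternative 1 | methyl (2Z)-2-(bromomethyl)-4-[(3S,6R)-2,6-dimethyl-3-[(2-methylpropanoyl)oxy]-6-(2-oxoethyl)cyclohex-1-en-1-yl]but-2-enoate | COC(=O)/C(CBr)=C/CC1=C(C)[C@@H](OC(=O)C(C)C)CC[C@]1(C)CC=O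
A3 | alternative 2 | cis-fused 6-(tert-butyldimethylsilyloxy)-2-methoxy-4a-methyl-4a,5,8,8a-tetrahydronaphthalene-1,4-dione (angular methyl configured as C10 of the target) | COC1=CC(=O)[C@]2(C)CC(O[Si](C)(C)C(C)(C)C)=CC[C@@H]2C1=O
A4 | alternative 2 | 2-methoxy-5-methyl-1,4-benzoquinone | COC1=CC(=O)C(C)=CC1=O
A5 | alternative 2 | 2-(tert-butyldimethylsilyloxy)buta-1,3-diene | C=CC(=C)O[Si](C)(C)C(C)(C)C
A6 | alternative 3 | 8β-(tert-butyldimethylsilyloxy) eudesma-3,5-diene carrying the C7 acetic methyl ester arm (7β, 10β-methyl) | COC(=O)C[C@H]1C=C2C(C)=CCC[C@]2(C)C[C@H]1O[Si](C)(C)C(C)(C)C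
A7 | alternative 3 | methyl 3-ethenyl-4-(tert-butyldimethylsilyloxy)-6,10-dimethyl-6-(prop-1-yn-1-yl)undec-9-enoate, configured at C3, C4 and C6 as C7, C8 and C10 of A6 | COC(=O)C[C@H]([C@H](O[Si](C)(C)C(C)(C)C)C[C@](C)(C#CC)CCC=C(C)C)C=C
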